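(All runs are calculated for an exercise, noise included.)

Count the half-lives that lie between a late reading of the target and the asked time.

| flask | substrate | remark | time |
|---|---|---|---|
| south-west | 0.25 M | run made earlier |  |
| south | 0.38 M | run made earlier |  |
| north-west | 0.84 M | run made earlier |  |
| Thursday's | 0.20 M |  | 25 h |
| Friday's | 0.40 M |  | 25 h |
| Wednesday's | 0.80 M |  | 25 h |

| run | time / h | target / % |
|---|---|---|
| south-west | 2.00 | 23.3 |
| south-west | 6.00 | 16.0 |
| south-west | 12.0 | 5.3 |
| south-west | 20.0 | 0 |
| south | 1.33 | 21.2 |
| south | 3.00 | 23.5 |
| south | 8.00 | 11.0 |
| south | 20.0 | 0.2 |
| north-west | 1.33 | 19.9 |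
| north-west | 3.00 | 22.2 |
| north-west | 8.00 | 10.0 |
| north-west | 20.0 | 1.2 |

(standard deviation of a reading: 1 percentage point)

1. [target] at the end for Thursday's, Friday's, Wednesday's, in this order
2. the shape of the row from first to last (rises, then falls / hardly changes / rises all the way / falls, then rises / falls all the way)

- what was read earlier has a scatter of 1 percentage point, one standard deviation
- what may be going on: substrate -> side product; substrate -> target; substrate -> intermediate; intermediate -> target; target -> over-reaction product; substrate <-> dormant form
- "hardly changes" means that all values lie within two and a half points (for a concentration: within two and a half percent of the largest)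

I build the flask up one process at a time. With substrate passing into target and nothing more, the target could not fall, yet the south run drops from 23.5% at 3.00 h to 11.0% at 8.00 h, so I add the over-reaction of the target. The south-west run reads 16.0% at 6.00 h and 5.3% at 12.0 h, which reads as 3.76 h, within the scatter of those readings; I call this the tail half-life, the time in which the target's percentage falls to half after its highest readings. The south and north-west runs read 21.2% and 19.9% at 1.33 h, although the north-west charge is 2.21 times the south charge, so I take the steps as first-order and use one percentage across the charges.

Counting from the south run's highest reading, 5.85 tail half-lives leave 0.409% by my estimate. But the south run's fall after that reading corresponds to 4.57 h, slower than the tail, and I read that as substrate still arriving. So I add this feed by starting the count later: from 12.0 h in the south-west run, 25 h lies 3.45 tail half-lives away, which leaves 0.484%, more than the first count. The intermediate might stretch the tail further, but the readings at 20.0 h are 0%, 0.2% and 1.2%, with a scatter of 1 percentage point, too close to zero for me to read a stretch from them, so I keep this percentage. My row is 9.67 × 10⁻⁴ M, 0.00193 M and 0.00387 M, rising all the way with the charge.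

The forecast, reasoning that “the kinetics are essentially first order”, gives 9.000 × 10⁻⁴ M, 0.0019 M and 0.0045 M, rises all the way, below mine for Thursday's flask and above mine for Wednesday's.

The flasks give 0.00108 M, 0.00216 M and 0.00433 M, rises all the way.

    substrate → side product (k = 1.90 × 10⁻⁵ s⁻¹)
    substrate → target (k = 9.70 × 10⁻⁵ s⁻¹)
    substrate → intermediate (k = 2.70 × 10⁻⁵ s⁻¹)
    intermediate → target (k = 3.60 × 10⁻⁵ s⁻¹)
    target → over-reaction product (k = 1.20 × 10⁻⁴ s⁻¹)
    substrate ⇌ dormant form (K = 0.460, k = 4.40 × 10⁻⁴ s⁻¹)

In Thursday's flask the passing of substrate into target has 99% of its turnover up to 25 h behind it at 12.5 h, when target stands at 4.45% and intermediate at 5.54%. Wednesday's flask holds the same 4.45% of target then, and the tail half-life carries that to 0.00356 M at 25 h, against 0.00433 M found. Thursday's target falls to 0.541% by 25 h, a tail half-life of 4.11 h, longer than the 1.6 h of its own over-reaction; at that moment target is being made at 0.669 of the rate at which it is used up, and the intermediate stands at 1.17%.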